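The ratio ρ of X to G, a selectivity, answers the question directly, because the asked share is ρ over one plus ρ.

| setting | dusk | spring | red | ochre | blue | green |
|---|---|---|---|---|---|---|
| E | 0.055 M | 0.22 M | 0.11 M | 0.11 M | 0.11 M | 0.11 M |
| Z | 0.95 equiv | 0.95 equiv | 0.950 equiv | 0.950 equiv | 0.950 equiv | 0.950 equiv |
| Q | 1 equiv | 1 equiv | 1.00 equiv | 1.00 equiv | 1.00 equiv | 1.00 equiv |
| temperature | 15 °C | 50 °C | 60 °C | 80 °C | 20 °C | 40 °C |
| remark | run made earlier | run made earlier |  |  |  |  |
| time |  |  | 5.0 min | 5.0 min | 5.0 min | 5.0 min |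

| run | time / min | X / % | G / % |
|---|---|---|---|
| dusk | 1.50 | 6.4 | 7.7 |
| dusk | 5.00 | 13.3 | 15.6 |
| dusk | 8.00 | 17.3 | 20.2 |
| dusk | 12.0 | 20.6 | 23.4 |
| dusk | 20.0 | 24.1 | 27.2 |
| dusk | 25.0 | 25.2 | 28.5 |
| dusk | 30.0 | 25.2 | 29.6 |
| spring | 0.667 | 42.3 | 29.6 |
| spring | 1.33 | 43.7 | 34.9 |
| spring | 2.00 | 43.2 | 37.8 |
| spring | 2.50 | 43.6 | 40.0 |
| spring | 3.00 | 43.0 | 40.3 |
| spring | 4.00 | 43.6 | 41.7 |
| spring | 5.00 | 44.6 | 43.2 |

(each reading ± 0.5 percentage points)

- the flask with the highest share of X in all that became X or G ("all alike" if they lie within 1.5 percentage points) (red / ochre / blue / green / all alike)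
- share of X in all that became X or G, red
- share of X in all that became X or G, ochre
- share of X in all that became X or G, blue
- share of X in all that became X or G, green

- the numbers in the tables scatter with a standard deviation of 0.5 percentage points

We read ρ at the last reading of each earlier run. Dusk gives 0.851 and spring gives 1.03. So from dusk at 15 °C to spring at 50 °C ρ as read grows by a factor of 1.21. We call this factor the step: what we take ρ to gain over that span of temperature, raised to a power for any other span.

Starting from spring, our reckoning gives ρ = 1.22 for ochre, 1.09 for red, 0.977 for green and 0.875 for blue. The shares are then 54.9%, 52.2%, 49.4% and 46.7%. We commit to ochre as highest, and its lead of 2.7 points over red is wider than the margin.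

Is one number enough? Not cleanly. In spring, ρ was 1.43 at 0.667 min and fell to 1.03 by 5.00 min, so it moves with time. In dusk it went from 0.831 to 0.851. The two runs also differ in c(E), 0.055 M against 0.22 M, and the new flasks stand at 0.11 M. The step is a quotient of these same two runs, so it carries both differences: from their first readings it comes to 1.72, against 1.21 from their last.

Unlike our reckoning, the forecast named green, with 47% for red, 41% for ochre, 47% for blue and 50% for green, and held that “early Z death should cut X noticeably” in ochre.

The flasks give ochre as highest: red 52.6%, ochre 56.5%, blue 49.2%, green 52.5%.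

    E + Q → G (k = 0.310 M⁻¹ s⁻¹, Ea = 49.0 kJ mol⁻¹)
    Q + Z → L (k = 0.860 M⁻¹ s⁻¹, Ea = 42.0 kJ mol⁻¹)
    E + Z → X (k = 0.860 M⁻¹ s⁻¹, Ea = 68.0 kJ mol⁻¹)
    2 Q → J (k = 0.0150 M⁻¹ s⁻¹, Ea = 73.0 kJ mol⁻¹)
    (constants at 60 °C)

Ochre keeps its share: left for 50.0 min, it still gives 55.9%. Now we carry the step to a further flask. Blue's result means ρ = 0.969. Raising the step for the span up to the neighbour, a repeat of blue at 35 °C, gives ρ = 1.05, a share of 51.2%. That neighbour gives 52.4%.

(All runs stem from a simulated flask for an exercise, noise included.)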